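**Retrosynthetic overview**
1. Target ⇐ oxidation of the C18 carbinol and global desilylation of the fully protected coupled product 40.
2. 40 ⇐ C11–C12 bond by a copper-catalysed anti-SN2′ allyl–alkyl coupling of the ring A/B alkylborate (from iodide 37) with the ring C/D allylic phosphate 19; this also sets C11 and places the C2=C3 alkene.
3. Fragment AB (37) ⇐ ring B from 2-methylcyclohex-2-enone (CBS reduction sets C21, cuprate addition C15, allylation/equilibration C14, methyl addition C24); ring A (oxepane) closed by 7-endo epoxide opening.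
4. Fragment CD (19) ⇐ six-membered enone (Robinson annulation) → asymmetric conjugate addition (C6) → one-carbon ring expansion to ring C → SmI2 ketyl–enone cyclisation closing ring D (C5, C9).
5. Ring order: B then A; cyclohexenone → C → D; the two bicycles are joined last.

Locants: ring C = C2(Me)=C3–C4–C5–C6–C10(Me2)–C11; ring D = C5–C6–C7–C8–C9(Me)(OH); bridge C12–C13; ring B = C14–C15(Me)–C21–C22–C23–C24(Me)(OH); ring A = C15–C16–C17–C18(=O)–C19(Me2)–O20–C21.
Assumption: the sense of induction of the chiral catalysts (phosphoramidite, CBS, Shi ketone) follows the usual empirical models; if one proves opposite, its antipode is used.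

**Fragment CD**

Step 1
Reactants: 1 2-methylpropanal; 2 pent-1-en-3-one
Product: 3 2,4,4-trimethylcyclohex-2-en-1-one
Conditions: H2SO4 (cat.), PhMe, 45 °C then reflux (Dean–Stark)
Reagents that add atoms: none
Why: Acid-catalysed Robinson annulation (Michael addition of the aldehyde enol, then aldol condensation of the ethyl-ketone CH2 onto the non-enolisable aldehyde); no stereocentre is formed.

Step 2
Reactants: 3 2,4,4-trimethylcyclohex-2-en-1-one
Product: 4 2,4,4-trimethylcyclohexa-2,5-dien-1-one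
Conditions: DDQ (1.3 equiv), 1,4-dioxane, reflux
Reagents that add atoms: none
Why: DDQ dehydrogenation of the ketone; only C5–C6 can be unsaturated because C4 is quaternary.

Step 3
Reactants: 5 but-3-en-2-one
Product: 6 2-(2-bromoethyl)-2-methyl-1,3-dioxolane
Conditions: HBr (g), HOCH2CH2OH, 0 °C → rt
Reagents that add atoms: hydrogen bromide (Br); ethane-1,2-diol (OCCO)
Why: Conjugate hydrobromination of the enone followed by in situ ketalisation gives the masked 3-oxobutyl bromide.

Step 4
Reactants: 6 2-(2-bromoethyl)-2-methyl-1,3-dioxolane; 4 2,4,4-trimethylcyclohexa-2,5-dien-1-one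
Product: 10 trimethyl({(3R)-4,4,6-trimethyl-3-[2-(2-methyl-1,3-dioxolan-2-yl)ethyl]cyclohexa-1,5-dien-1-yl}oxy)silane, via Grignard reagent 7 (not isolated), via dialkylzinc 8 (not isolated), via zinc enolate 9 (not isolated)
Conditions: 6, Mg, THF, 40 °C; ZnCl2 (0.5 equiv), then 1,4-dioxane, filter; Cu(OTf)2 (2 mol %), (S,R,R)-binaphthol-derived N,N-bis(1-phenylethyl)phosphoramidite (4 mol %), 4, PhMe, −30 °C; then TMSCl, Et3N, −30 → 0 °C
Reagents that add atoms: chlorotrimethylsilane (C[Si](C)(C)Cl)
Why: Copper-catalysed asymmetric conjugate addition of a dialkylzinc with silyl trapping of the enolate; the alkyl group adds to the unsubstituted enone half (the 2-methyl enone is far less electrophilic) and the ligand sets C6 (R), the stereocentre that controls ring C/D.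

Step 5
Reactants: 10 silyl dienol ether from step 4
Product: 11 trimethyl({(5R)-2,4,4-trimethyl-5-[2-(2-methyl-1,3-dioxolan-2-yl)ethyl]bicyclo[4.1.0]hept-2-en-1-yl}oxy)silane (cyclopropane CH2 anti to the side chain)
Conditions: Et2Zn, CH2I2, CH2Cl2, 0 °C → rt
Reagents that add atoms: diiodomethane (ICI)
Why: Furukawa–Simmons–Smith cyclopropanation is selective for the electron-rich silyl enol ether alkene; the two new cyclopropane centres are destroyed in the next step.

Step 6
Reactants: 11 silyloxy vinylcyclopropane from step 5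
Product: 13 (5R)-2,4,4-trimethyl-5-[2-(2-methyl-1,3-dioxolan-2-yl)ethyl]cyclohepta-2,6-dien-1-one, via chloro ketone 12 (not isolated)
Conditions: FeCl3 (2.2 equiv), DMF, 0 °C; then NaOAc, MeOH, reflux
Reagents that add atoms: none
Why: Saegusa-type one-carbon ring expansion: oxidation to the alkoxy radical, β-scission of the internal cyclopropane bond and chlorine capture give the β-chloro ketone, which loses HCl (E1cB) to the cross-conjugated cycloheptadienone; C6 is untouched.

Step 7
Reactants: 13 dienone ketal from step 6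
Product: 14 (5R)-2,4,4-trimethyl-5-(3-oxobutyl)cyclohepta-2,6-dien-1-one
Conditions: 1 M HCl, THF, rt
Reagents that add atoms: water (O)
Why: Acid hydrolysis of the dioxolane releases the methyl ketone.

Step 8
Reactants: 14 (5R)-2,4,4-trimethyl-5-(3-oxobutyl)cyclohepta-2,6-dien-1-one
Product: 16 (1R,3aR,8aR)-1-hydroxy-1,4,4,6-tetramethyl-1,2,3,3a,4,8a-hexahydroazulen-7(8H)-one (cis-fused; OH cis to both ring-fusion H), via samarium dienolate 15 (not isolated)
Conditions: SmI2 (2.2 equiv), HMPA (8 equiv), THF, −78 °C; then sat. aq. NH4Cl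
Reagents that add atoms: none
Why: SmI2 ketyl–olefin reductive cyclisation (5-exo) onto C5 of the C4=C5 enone; the tether on C6 enforces the cis ring fusion, and the bulky samarium-bound oxygen turns away from C4, so the C9 hydroxyl ends trans to C4 (cis to H5) as in the target. The dienolate is protonated at C4 on quench, leaving the C2=C11 enone.

Step 9
Reactants: 16 hydroxy enone from step 8
Product: 17 (1R,3aR,8aR)-1,4,4,6-tetramethyl-1-(triethylsilyloxy)-1,2,3,3a,4,8a-hexahydroazulen-7(8H)-one
Conditions: TESOTf, 2,6-lutidine, CH2Cl2, −78 → 0 °C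
Reagents that add atoms: triethylsilyl trifluoromethanesulfonate (CC[Si](CC)(CC)OS(=O)(=O)C(F)(F)F)
Why: Silyl triflate silylation of the tertiary alcohol, so that no free hydroxyl interferes with the borate coupling.

Step 10
Reactants: 17 silyl ether enone from step 9
Product: 18 (1R,3aR,7R,8aR)-1,4,4,6-tetramethyl-1-(triethylsilyloxy)-1,2,3,3a,4,7,8,8a-octahydroazulen-7-ol (C3 hydroxyl on the face opposite ring D)
Conditions: (S)-Me-CBS (20 mol %), BH3·SMe2, THF, −40 °C; MeOH
Reagents that add atoms: none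
Why: Corey–Bakshi–Shibata reduction under reagent control (alkenyl side as large group, CH2 as small) gives the (R)-allylic alcohol; this auxiliary C3 centre later relays its configuration to C11.

Step 11
Reactants: 18 allylic alcohol from step 10
Product: 19 diethyl (1R,3aR,7R,8aR)-1,4,4,6-tetramethyl-1-(triethylsilyloxy)-1,2,3,3a,4,7,8,8a-octahydroazulen-7-yl phosphate
Conditions: ClP(O)(OEt)2, Et3N, DMAP (cat.), CH2Cl2, 0 °C; used without chromatography
Reagents that add atoms: diethyl chlorophosphate (CCOP(=O)(Cl)OCC)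
Why: O-phosphorylation of the secondary allylic alcohol with retention gives the leaving group for the allylic coupling.

**Fragment AB**

Step 12
Reactants: 20 2-methylcyclohex-2-en-1-one
Product: 21 (1R)-2-methylcyclohex-2-en-1-ol
Conditions: (S)-Me-CBS (10 mol %), BH3·SMe2, THF, −20 °C
Reagents that add atoms: none
Why: Corey–Bakshi–Shibata 1,2-reduction of the α-substituted six-membered enone (alkenyl side as large group) sets the future C21 carbinol centre.

Step 13
Reactants: 21 (1R)-2-methylcyclohex-2-en-1-ol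
Product: 22 tert-butyldimethyl{[(1R)-2-methylcyclohex-2-en-1-yl]oxy}silane
Conditions: TBSCl, imidazole, DMF, rt
Reagents that add atoms: tert-butyldimethylsilyl chloride (CC(C)(C)[Si](C)(C)Cl)
Why: Standard silylation; the bulky ether later shields its own allylic C–H and directs the cuprate.

Step 14
Reactants: 22 silyl ether from step 13
Product: 23 (4R)-4-[(tert-butyldimethylsilyl)oxy]-3-methylcyclohex-2-en-1-one
Conditions: Pd(OH)2/C (5 mol %), t-BuOOH (5 equiv), K2CO3 (0.25 equiv), CH2Cl2, 0 °C → rt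
Reagents that add atoms: tert-butyl hydroperoxide (CC(C)(C)OO)
Why: Catalytic allylic oxidation (tert-butylperoxy radical chain) converts the unhindered ring allylic CH2 into the enone carbonyl; the silyloxy-bearing methine is shielded and the stereocentre is untouched.

Step 15
Reactants: 24 5-bromo-2-methylpent-2-ene; 23 (4R)-4-[(tert-butyldimethylsilyl)oxy]-3-methylcyclohex-2-en-1-one
Product: 26 tert-butyldimethyl({(1R,2R)-2-methyl-2-(4-methylpent-3-en-1-yl)-4-[(trimethylsilyl)oxy]cyclohex-3-en-1-yl}oxy)silane, via Grignard reagent 25 (not isolated)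
Conditions: 24, Mg, THF; CuBr·SMe2 (10 mol %), TMSCl, HMPA, 23, THF, −78 → −40 °C
Reagents that add atoms: chlorotrimethylsilane (C[Si](C)(C)Cl)
Why: TMSCl-accelerated copper-catalysed conjugate addition of the homoprenyl Grignard reagent occurs anti to the adjacent silyloxy group, creating the C15 quaternary centre (chain trans to O21) and a regiodefined silyl enol ether.

Step 16
Reactants: 26 silyl enol ether from step 15
Product: 28 (3R,4R)-4-[(tert-butyldimethylsilyl)oxy]-3-methyl-3-(4-methylpent-3-en-1-yl)-2-(prop-2-en-1-yl)cyclohexan-1-one (C2 epimer mixture), via lithium enolate 27 (not isolated)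
Conditions: MeLi, THF, 0 °C; then allyl bromide, HMPA, −78 → 0 °C
Reagents that add atoms: allyl bromide (C=CCBr)
Why: Si–O cleavage with MeLi gives the regiospecific lithium enolate, which is C-allylated at C14; the C14 configuration is immaterial here because it is set by equilibration in step 20.

Step 17
Reactants: 28 allyl ketone from step 16
Product: 29 (3R,4R)-4-hydroxy-3-methyl-3-(4-methylpent-3-en-1-yl)-2-(prop-2-en-1-yl)cyclohexan-1-one (C2 epimer mixture)
Conditions: TBAF, THF, rt
Reagents that add atoms: none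
Why: Fluoride desilylation frees the C21 hydroxyl before the epoxide is made, so no alkoxide ever meets the epoxide.

Step 18
Reactants: 29 hydroxy ketone from step 17
Product: 30 (3R,4R)-3-{2-[(2R)-3,3-dimethyloxiran-2-yl]ethyl}-4-hydroxy-3-methyl-2-(prop-2-en-1-yl)cyclohexan-1-one (C2 epimer mixture)
Conditions: D-fructose-derived Shi ketone (30 mol %), KHSO5 (Oxone), K2CO3, Bu4NHSO4, MeCN/(MeO)2CH2/aq. buffer pH 10.5, 0 °C
Reagents that add atoms: potassium peroxymonosulfate ([K+].[O-]S(=O)(=O)OO)
Why: Shi epoxidation (chiral dioxirane) is selective for the trisubstituted alkene over the allyl group and gives one C18 epimer, which keeps all later intermediates single compounds although C18 finally becomes the ketone.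

Step 19
Reactants: 30 epoxy alcohol from step 18
Product: 31 (3R,5aR,9aR)-3-hydroxy-2,2,5a-trimethyl-6-(prop-2-en-1-yl)octahydro-1-benzoxepin-7(2H)-one (trans-fused; C6 epimer mixture)
Conditions: CSA (10 mol %), CH2Cl2, 0 °C
Reagents that add atoms: none
Why: Acid-catalysed 7-endo epoxide opening: the equatorial C21 hydroxyl attacks the tertiary C19 (Markovnikov, SN1-like), while the 6-exo path needs SN2 attack at the neopentyl-type C18; C18 keeps its oxygen with retention and the oxepane is trans-fused.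

Step 20
Reactants: 31 bicyclic hydroxy ketone from step 19
Product: 32 (3R,5aR,6R,9aR)-3-hydroxy-2,2,5a-trimethyl-6-(prop-2-en-1-yl)octahydro-1-benzoxepin-7(2H)-one (allyl equatorial and cis to the angular methyl)
Conditions: NaOMe (0.5 equiv), MeOH, rt; minor epimer recycled
Reagents that add atoms: none
Why: Base-mediated epimerisation α to the C24 ketone in the rigid trans-fused bicycle places the C14 allyl group equatorial (the axial epimer suffers two 1,3-diaxial interactions), which is the target C14 configuration; the ratio is expected to be moderate, roughly 4:1.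

Step 21
Reactants: 32 equilibrated hydroxy ketone from step 20
Product: 33 (3R,5aR,6R,7S,9aR)-2,2,5a,7-tetramethyl-6-(prop-2-en-1-yl)decahydro-1-benzoxepine-3,7-diol
Conditions: MeMgBr (4 equiv), CeCl3 (4 equiv), THF, −78 → 0 °C
Reagents that add atoms: methylmagnesium bromide (C[Mg]Br)
Why: Organocerium 1,2-addition without enolisation; the axial C15 methyl blocks the axial trajectory, so methyl enters equatorially and the C24 hydroxyl ends axial, syn to the angular methyl as in the target.

Step 22
Reactants: 33 diol from step 21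
Product: 34 bis(triethylsilyl) ether of 33 (C18–OSiEt3 plus C24–OSiEt3)
Conditions: TESOTf (3 equiv), 2,6-lutidine, CH2Cl2, 0 °C
Reagents that add atoms: triethylsilyl trifluoromethanesulfonate (CC[Si](CC)(CC)OS(=O)(=O)C(F)(F)F)
Why: Silyl triflate silylation of both hydroxyls; protecting the tertiary C24 alcohol prevents tetrahydrofuran formation once C12 carries iodide.

Step 23
Reactants: 34 bis-silyl ether from step 22
Product: 36 2-[(3R,5aR,6R,7S,9aR)-2,2,5a,7-tetramethyl-3,7-bis(triethylsilyloxy)decahydro-1-benzoxepin-6-yl]ethan-1-ol, via aldehyde 35 (not isolated)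
Conditions: O3, CH2Cl2/MeOH, −78 °C; then NaBH4, −78 → 0 °C
Reagents that add atoms: ozone ([O-][O+]=O)
Why: Ozonolysis of the only remaining alkene with reductive work-up trims the allyl group to the two-carbon C13–C12 alcohol.

Step 24
Reactants: 36 primary alcohol from step 23
Product: 37 (3R,5aR,6R,7S,9aR)-6-(2-iodoethyl)-2,2,5a,7-tetramethyl-3,7-bis(triethylsilyloxy)decahydro-1-benzoxepine
Conditions: I2, PPh3, imidazole, CH2Cl2, 0 °C
Reagents that add atoms: iodine (II)
Why: Appel-type iodination of the primary alcohol under buffered conditions that leave the silyl ethers intact.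

**Fragment union and end game**

Step 25
Reactants: 37 fragment AB iodide; 19 fragment CD allylic phosphate
Product: 40 coupled product: target skeleton bearing C18–OSiEt3 (R) in place of the ketone plus C9–OSiEt3 plus C24–OSiEt3, via alkyllithium 38 (not isolated), via lithium alkylborate 39 (not isolated)
Conditions: 37, t-BuLi (2.1 equiv), Et2O, −78 °C; B-methoxy-9-BBN, THF, −78 °C → rt; then 19, CuOAc (15 mol %), THF, 0 → 45 °C
Reagents that add atoms: none
Why: Proposed new method: alkyl transfer from the tetracoordinate borate 39 to monovalent copper gives a neutral alkylcopper that binds C2=C11 on the face opposite the phosphate, adds oxidatively at C11 to a trivalent σ-allylcopper and reductively eliminates before allyl isomerisation, so the C3 configuration is relayed to C11 (new bond on the ring D face, anti to the leaving group) and the alkene moves to C2=C3; the closest known reaction type is the copper-catalysed γ-selective, anti-stereospecific allyl–alkyl coupling of B-alkyl-9-BBN ate complexes with allylic phosphates, not yet shown for a neopentylic γ-carbon of a 2-methylcycloheptenyl phosphate, for a lithium methoxyborate made from an alkyl iodide, or for two fully elaborated fragments.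

Step 26
Reactants: 40 tris-silyl ether from step 25
Product: 41 (18R)-triol: target skeleton with a C18 carbinol in place of the ketone
Conditions: HF·pyridine, pyridine, THF, 0 °C → rt
Reagents that add atoms: none
Why: Buffered fluoride cleavage removes the three triethylsilyl ethers without ionising the tertiary alcohols or moving the trisubstituted alkene.

Step 27
Reactants: 41 triol from step 26
Product: 42 target
Conditions: Dess–Martin periodinane, CH2Cl2, 0 °C → rt
Reagents that add atoms: none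
Why: Dess–Martin oxidation converts the only secondary alcohol (C18) into the ketone; the two tertiary alcohols and the alkene do not react, and the auxiliary C18 centre disappears.

**Compound list**
1 | 2-methylpropanal | CC(C)C=O | starting material
2 | pent-1-en-3-one | CCC(=O)C=C | starting material
3 | 2,4,4-trimethylcyclohex-2-en-1-one | CC1=CC(C)(C)CCC1=O | intermediate
4 | 2,4,4-trimethylcyclohexa-2,5-dien-1-one | CC1=CC(C)(C)C=CC1=O | intermediate
5 | but-3-en-2-one | CC(=O)C=C | starting material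
6 | 2-(2-bromoethyl)-2-methyl-1,3-dioxolane | CC1(CCBr)OCCO1 | intermediate
7 | [2-(2-methyl-1,3-dioxolan-2-yl)ethyl]magnesium bromide (not isolated) | CC1(CC[Mg]Br)OCCO1 | intermediate
8 | bis[2-(2-methyl-1,3-dioxolan-2-yl)ethyl]zinc (not isolated) | CC1(CC[Zn]CCC2(C)OCCO2)OCCO1 | intermediate
9 | alkylzinc enolate of the (R)-conjugate adduct (not isolated) | CC1(CC[Zn]OC2=C[C@@H](CCC3(C)OCCO3)C(C)(C)C=C2C)OCCO1 | intermediate
10 | trimethyl({(3R)-4,4,6-trimethyl-3-[2-(2-methyl-1,3-dioxolan-2-yl)ethyl]cyclohexa-1,5-dien-1-yl}oxy)silane | C[Si](C)(C)OC1=C[C@@H](CCC2(C)OCCO2)C(C)(C)C=C1C | intermediate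
11 | trimethyl({(5R)-2,4,4-trimethyl-5-[2-(2-methyl-1,3-dioxolan-2-yl)ethyl]bicyclo[4.1.0]hept-2-en-1-yl}oxy)silane, cyclopropane CH2 anti to the side chain | C[Si](C)(C)O[C@@]12C[C@@H]1[C@@H](CCC1(C)OCCO1)C(C)(C)C=C2C | intermediate
12 | 6-chloro-2,4,4-trimethyl-5-[2-(2-methyl-1,3-dioxolan-2-yl)ethyl]cyclohept-2-en-1-one, C5 as in 13, epimers at the C–Cl carbon (not isolated) | O=C1CC(Cl)[C@@H](CCC2(C)OCCO2)C(C)(C)C=C1C | intermediate
13 | (5R)-2,4,4-trimethyl-5-[2-(2-methyl-1,3-dioxolan-2-yl)ethyl]cyclohepta-2,6-dien-1-one | O=C1C=C[C@@H](CCC2(C)OCCO2)C(C)(C)C=C1C | intermediate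
14 | (5R)-2,4,4-trimethyl-5-(3-oxobutyl)cyclohepta-2,6-dien-1-one | O=C1C=C[C@@H](CCC(C)=O)C(C)(C)C=C1C | intermediate
15 | bis(diiodosamarium) alkoxide–dienolate of 16 (not isolated) | I[Sm](I)OC1=C[C@@H]2[C@@H](CC[C@@]2(C)O[Sm](I)I)C(C)(C)C=C1C | intermediate
16 | (1R,3aR,8aR)-1-hydroxy-1,4,4,6-tetramethyl-1,2,3,3a,4,8a-hexahydroazulen-7(8H)-one, cis-fused, OH cis to the ring-fusion hydrogens | O=C1C[C@@H]2[C@@H](CC[C@@]2(C)O)C(C)(C)C=C1C | intermediate
17 | (1R,3aR,8aR)-1,4,4,6-tetramethyl-1-(triethylsilyloxy)-1,2,3,3a,4,8a-hexahydroazulen-7(8H)-one | O=C1C[C@@H]2[C@@H](CC[C@@]2(C)O[Si](CC)(CC)CC)C(C)(C)C=C1C | intermediate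
18 | (1R,3aR,7R,8aR)-1,4,4,6-tetramethyl-1-(triethylsilyloxy)-1,2,3,3a,4,7,8,8a-octahydroazulen-7-ol | O[C@@H]1C[C@@H]2[C@@H](CC[C@@]2(C)O[Si](CC)(CC)CC)C(C)(C)C=C1C | intermediate
19 | diethyl (1R,3aR,7R,8aR)-1,4,4,6-tetramethyl-1-(triethylsilyloxy)-1,2,3,3a,4,7,8,8a-octahydroazulen-7-yl phosphate | CCOP(=O)(OCC)O[C@@H]1C[C@@H]2[C@@H](CC[C@@]2(C)O[Si](CC)(CC)CC)C(C)(C)C=C1C | intermediate
20 | 2-methylcyclohex-2-en-1-one | CC1=CCCCC1=O | starting material
21 | (1R)-2-methylcyclohex-2-en-1-ol | O[C@@H]1CCCC=C1C | intermediate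
22 | tert-butyldimethyl{[(1R)-2-methylcyclohex-2-en-1-yl]oxy}silane | CC(C)(C)[Si](C)(C)O[C@@H]1CCCC=C1C | intermediate
23 | (4R)-4-[(tert-butyldimethylsilyl)oxy]-3-methylcyclohex-2-en-1-one | CC(C)(C)[Si](C)(C)O[C@@H]1CCC(=O)C=C1C | intermediate
24 | 5-bromo-2-methylpent-2-ene | CC(C)=CCCBr | starting material
25 | (4-methylpent-3-en-1-yl)magnesium bromide (not isolated) | CC(C)=CCC[Mg]Br | intermediate
26 | tert-butyldimethyl({(1R,2R)-2-methyl-2-(4-methylpent-3-en-1-yl)-4-[(trimethylsilyl)oxy]cyclohex-3-en-1-yl}oxy)silane | CC(C)(C)[Si](C)(C)O[C@@H]1CCC(O[Si](C)(C)C)=C[C@@]1(C)CCC=C(C)C | intermediate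
27 | lithium enolate corresponding to 26 (not isolated) | CC(C)(C)[Si](C)(C)O[C@@H]1CCC(O[Li])=C[C@@]1(C)CCC=C(C)C | intermediate
28 | (3R,4R)-4-[(tert-butyldimethylsilyl)oxy]-3-methyl-3-(4-methylpent-3-en-1-yl)-2-(prop-2-en-1-yl)cyclohexan-1-one, C2 epimer mixture | CC(C)(C)[Si](C)(C)O[C@@H]1CCC(=O)C(CC=C)[C@@]1(C)CCC=C(C)C | intermediate
29 | (3R,4R)-4-hydroxy-3-methyl-3-(4-methylpent-3-en-1-yl)-2-(prop-2-en-1-yl)cyclohexan-1-one, C2 epimer mixture | O[C@@H]1CCC(=O)C(CC=C)[C@@]1(C)CCC=C(C)C | intermediate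
30 | (3R,4R)-3-{2-[(2R)-3,3-dimethyloxiran-2-yl]ethyl}-4-hydroxy-3-methyl-2-(prop-2-en-1-yl)cyclohexan-1-one, C2 epimer mixture | O[C@@H]1CCC(=O)C(CC=C)[C@@]1(C)CC[C@H]1OC1(C)C | intermediate
31 | (3R,5aR,9aR)-3-hydroxy-2,2,5a-trimethyl-6-(prop-2-en-1-yl)octahydro-1-benzoxepin-7(2H)-one, trans-fused, C6 epimer mixture | C=CCC1[C@@]2(C)CC[C@@H](O)C(C)(C)O[C@@H]2CCC1=O | intermediate
32 | (3R,5aR,6R,9aR)-3-hydroxy-2,2,5a-trimethyl-6-(prop-2-en-1-yl)octahydro-1-benzoxepin-7(2H)-one | C=CC[C@@H]1[C@@]2(C)CC[C@@H](O)C(C)(C)O[C@@H]2CCC1=O | intermediate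
33 | (3R,5aR,6R,7S,9aR)-2,2,5a,7-tetramethyl-6-(prop-2-en-1-yl)decahydro-1-benzoxepine-3,7-diol | C=CC[C@@H]1[C@@]2(C)CC[C@@H](O)C(C)(C)O[C@@H]2CC[C@]1(C)O | intermediate
34 | 3,7-bis(triethylsilyl) ether of 33 | C=CC[C@@H]1[C@@]2(C)CC[C@@H](O[Si](CC)(CC)CC)C(C)(C)O[C@@H]2CC[C@]1(C)O[Si](CC)(CC)CC | intermediate
35 | 2-[(3R,5aR,6R,7S,9aR)-2,2,5a,7-tetramethyl-3,7-bis(triethylsilyloxy)decahydro-1-benzoxepin-6-yl]acetaldehyde (not isolated) | O=CC[C@@H]1[C@@]2(C)CC[C@@H](O[Si](CC)(CC)CC)C(C)(C)O[C@@H]2CC[C@]1(C)O[Si](CC)(CC)CC | intermediate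
36 | 2-[(3R,5aR,6R,7S,9aR)-2,2,5a,7-tetramethyl-3,7-bis(triethylsilyloxy)decahydro-1-benzoxepin-6-yl]ethan-1-ol | OCC[C@@H]1[C@@]2(C)CC[C@@H](O[Si](CC)(CC)CC)C(C)(C)O[C@@H]2CC[C@]1(C)O[Si](CC)(CC)CC | intermediate
37 | (3R,5aR,6R,7S,9aR)-6-(2-iodoethyl)-2,2,5a,7-tetramethyl-3,7-bis(triethylsilyloxy)decahydro-1-benzoxepine | ICC[C@@H]1[C@@]2(C)CC[C@@H](O[Si](CC)(CC)CC)C(C)(C)O[C@@H]2CC[C@]1(C)O[Si](CC)(CC)CC | intermediate
38 | alkyllithium from 37, Li in place of I (not isolated) | [Li]CC[C@@H]1[C@@]2(C)CC[C@@H](O[Si](CC)(CC)CC)C(C)(C)O[C@@H]2CC[C@]1(C)O[Si](CC)(CC)CC | intermediate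
39 | lithium B-alkyl-B-methoxy-9-borabicyclo[3.3.1]nonane ate complex of the fragment AB alkyl group (not isolated) | [Li+].CO[B-]1(C2CCCC1CCC2)CC[C@@H]1[C@@]2(C)CC[C@@H](O[Si](CC)(CC)CC)C(C)(C)O[C@@H]2CC[C@]1(C)O[Si](CC)(CC)CC | intermediate
40 | coupled tris(triethylsilyl) ether: target skeleton with C18 (R)-OSiEt3 in place of the ketone, C9–OSiEt3 and C24–OSiEt3 | CC1=CC[C@@H]2[C@@H](CC[C@@]2(C)O[Si](CC)(CC)CC)C(C)(C)[C@H]1CC[C@@H]1[C@@]2(C)CC[C@@H](O[Si](CC)(CC)CC)C(C)(C)O[C@@H]2CC[C@]1(C)O[Si](CC)(CC)CC | intermediate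
41 | (18R)-triol: target skeleton with a C18 carbinol in place of the ketone | CC1=CC[C@@H]2[C@@H](CC[C@@]2(C)O)C(C)(C)[C@H]1CC[C@@H]1[C@@]2(C)CC[C@@H](O)C(C)(C)O[C@@H]2CC[C@]1(C)O | intermediate
42 | target | CC1=CC[C@@H]2[C@@H](CC[C@@]2(C)O)C(C)(C)[C@H]1CC[C@@H]1[C@@]2(C)CCC(=O)C(C)(C)O[C@@H]2CC[C@]1(C)O | target

**Step count and risk**

Total step count: 27. Longest linear sequence: 16 steps (steps 12–24 from 2-methylcyclohex-2-en-1-one, then steps 25–27); the fragment CD branch contributes 11 steps (1–11).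

The three steps most likely to fail:

- **Step 25 (the proposed new coupling).** The γ-carbon C11 is neopentylic and must be attacked on the face of ring D; direct SN2 at C3 or elimination to the diene may win. Fallback with known chemistry: it sets out from alcohol 18 and iodide 37. Alcohol 18 is esterified (pyridine-2-carboxylic acid, DCC, DMAP) to the allylic picolinate F1. Iodide 37 is converted (t-BuLi, then MgBr2·OEt2) into the alkylmagnesium bromide F2. F2 and F1 are combined with CuBr·SMe2 (1 equiv) in THF at −40 → 0 °C; the chelating picolinate leaving group gives the established stoichiometric copper-mediated anti-SN2′ substitution. The fallback comes back to the route at 40.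

- **Step 8 (SmI2 cyclisation).** The cross-conjugated dienone may be over-reduced, or the C9 epimer ratio may be poor. Fallback: it sets out from 14, which is converted (LiN(i-Pr)2, Et3SiCl, THF, −78 °C) into the terminal triethylsilyl enol ether F3. Fe(acac)3 (cat.) and PhSiH3 in EtOH/ethylene glycol at 60 °C then effect a hydrogen-atom-transfer radical conjugate addition: the tertiary α-silyloxy radical at C9 closes 5-exo onto C5 (cis fusion, silyloxy group away from C4). This gives the silyl ether directly, so the fallback comes back at 17 and bypasses 16.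

- **Step 6 (ring expansion).** The alkenyl-substituted silyloxycyclopropane and the ketal may not survive FeCl3, or chloride elimination may be unclean. Fallback: it sets out from 10. Dibromocarbene addition (CHBr3, KOt-Bu, pentane, −20 °C) gives the dibromocyclopropane F4. Warming in toluene with pyridine opens the ring with loss of bromotrimethylsilane to the ring-expanded bromo dienone F5. Reductive debromination (Pd(PPh3)4 cat., Bu3SnH, THF) comes back to the route at 13.

Further compounds
F1 | step 25 | (1R,3aR,7R,8aR)-1,4,4,6-tetramethyl-1-(triethylsilyloxy)-1,2,3,3a,4,7,8,8a-octahydroazulen-7-yl pyridine-2-carboxylate | O=C(O[C@@H]1C[C@@H]2[C@@H](CC[C@@]2(C)O[Si](CC)(CC)CC)C(C)(C)C=C1C)c1ccccn1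
F2 | step 25 | alkylmagnesium bromide from 37 (MgBr in place of I) | Br[Mg]CC[C@@H]1[C@@]2(C)CC[C@@H](O[Si](CC)(CC)CC)C(C)(C)O[C@@H]2CC[C@]1(C)O[Si](CC)(CC)CC
F3 | step 8 | (5R)-2,4,4-trimethyl-5-{3-[(triethylsilyl)oxy]but-3-en-1-yl}cyclohepta-2,6-dien-1-one | C=C(CC[C@@H]1C=CC(=O)C(C)=CC1(C)C)O[Si](CC)(CC)CC
F4 | step 6 | ({(5R)-7,7-dibromo-2,4,4-trimethyl-5-[2-(2-methyl-1,3-dioxolan-2-yl)ethyl]bicyclo[4.1.0]hept-2-en-1-yl}oxy)trimethylsilane, cyclopropane diastereomers | C[Si](C)(C)OC12C(Br)(Br)C1[C@@H](CCC1(C)OCCO1)C(C)(C)C=C2C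
F5 | step 6 | (5R)-7-bromo-2,4,4-trimethyl-5-[2-(2-methyl-1,3-dioxolan-2-yl)ethyl]cyclohepta-2,6-dien-1-one | O=C1C(Br)=C[C@@H](CCC2(C)OCCO2)C(C)(C)C=C1C
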